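**Plan**

- Numbering: C1 is the methyl ester carbonyl and C7 the acid carbon; in this numbering the target is (2R,6S). C4 is the central methylene, and its neighbours C3 and C5 are each β to a carboxyl carbon. C4 can therefore arrive as the carbon of CO between two 2-substituted propanoate (homoenolate-type) halves. No ring has to close; the furan ring and the Me2C=CH alkene are side-chain spectators.
- Retrosynthesis: the C7 acid comes from a 2-(trimethylsilyl)ethyl ester and the C4 methylene from a C4 ketone. C3–C4 and C4–C5 are cut together to give CO, a β-zincio methyl ester (C1–C3 half) and a β-iodo silylethyl ester (C5–C7 half). Each half is then cut at its side-chain end (furan–CH2 bond; isopropylidene C=C) and at the Cα–CH2 bond.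
- Forward: furan half (steps 1–6), alkene half (steps 7–12), three-component joining at C4 (step 13), removal of the C4 oxygen and release of the acid (steps 14–16).
- Stereochemistry: C6 comes from (S)-4-benzyloxazolidin-2-one and C2 from (R)-4-benzyloxazolidin-2-one. Each is set by hydroxymethylation of a chelated titanium Z-enolate anti to the benzyl group, and neither centre is enolised afterwards.

Key step: step 13

Remark: the furan and the trisubstituted alkene are introduced only after the TiCl4/formaldehyde steps, because both would be attacked by Lewis-acid-activated formaldehyde; a terminal alkene is carried instead.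

**Step 1**
Reactants: 1 pent-4-enoic acid; 2 (S)-4-benzyloxazolidin-2-one
Product: 4 (S)-4-benzyl-3-(pent-4-enoyl)oxazolidin-2-one, via mixed pivalic anhydride 3 (not isolated)
Conditions: PivCl, Et3N, THF, −20 °C; then LiCl, 2, −20 °C → rt
Reagents that add atoms: none
Why: N-acylation of the oxazolidinone through a mixed anhydride, in which the hindered pivaloyl carbonyl directs the LiCl-activated auxiliary to the pentenoyl carbonyl.

**Step 2**
Reactants: 4 (S)-4-benzyl-3-(pent-4-enoyl)oxazolidin-2-one
Product: 6 (S)-4-benzyl-3-[(2R)-2-(hydroxymethyl)pent-4-enoyl]oxazolidin-2-one, via trichlorotitanium Z-enolate 5 (not isolated)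
Conditions: TiCl4, iPr2NEt, CH2Cl2, 0 °C; then 1,3,5-trioxane, TiCl4, 0 °C; aq NH4Cl
Reagents that add atoms: 1,3,5-trioxane, C1OCOCO1
Why: Evans-type titanium enolate hydroxymethylation, in which the chelated Z-enolate is attacked by TiCl4-activated formaldehyde on the face opposite the benzyl group and so sets the future C6 centre as (2R) in 6, while the monosubstituted alkene is too weak a nucleophile to compete.

**Step 3**
Reactants: 6 (S)-4-benzyl-3-[(2R)-2-(hydroxymethyl)pent-4-enoyl]oxazolidin-2-one
Product: 8 (2R)-2-(hydroxymethyl)pent-4-enoic acid, via lithium peroxycarboxylate 7 (not isolated)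
Conditions: LiOH·H2O, 30% H2O2, THF/H2O, 0 °C; then aq Na2SO3; HCl to pH 2
Reagents that add atoms: hydrogen peroxide, OO
Why: Hydroperoxide cleavage of the N-acyl oxazolidinone, in which the hydroperoxide anion attacks the exocyclic carbonyl selectively and is too weak a base to epimerise the α-centre or to attack the terminal alkene, the auxiliary being recovered.

**Step 4**
Reactants: 8 (2R)-2-(hydroxymethyl)pent-4-enoic acid; 9 2-(trimethylsilyl)ethanol
Product: 10 2-(trimethylsilyl)ethyl (2R)-2-(hydroxymethyl)pent-4-enoate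
Conditions: EDC·HCl, DMAP (cat.), 9 (5 equiv), CH2Cl2, 0 °C → rt
Reagents that add atoms: none
Why: Steglich esterification, in which the large excess of 9 should outcompete the substrate's own primary hydroxyl for the acylpyridinium intermediate and no base strong enough to epimerise C2 is present.

**Step 5**
Reactants: 10 2-(trimethylsilyl)ethyl (2R)-2-(hydroxymethyl)pent-4-enoate; 11 3-bromofuran
Product: 13 2-(trimethylsilyl)ethyl (2R)-5-(furan-3-yl)-2-(hydroxymethyl)pentanoate, via bis-borabicyclononane adduct 12 (not isolated)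
Conditions: 9-BBN (2.3 equiv), THF, 0 °C → rt; then 11, PdCl2(dppf) (5 mol %), K3PO4 (3 M aq), DMF, 50 °C
Reagents that add atoms: none
Why: Anti-Markovnikov hydroboration of the terminal alkene (the hydroxyl is capped as a borinate with loss of hydrogen) followed by B-alkyl Suzuki–Miyaura coupling of the primary alkylborane with the heteroaryl bromide, the stereocentre taking no part.

**Step 6**
Reactants: 13 2-(trimethylsilyl)ethyl (2R)-5-(furan-3-yl)-2-(hydroxymethyl)pentanoate
Product: 14 2-(trimethylsilyl)ethyl (2S)-5-(furan-3-yl)-2-(iodomethyl)pentanoate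
Conditions: PPh3, imidazole, I2 (premixed), CH2Cl2, 0 °C, dark
Reagents that add atoms: iodine, II
Why: Appel-type iodination by SN2 displacement of the primary alkoxyphosphonium ion, with no free iodine left for the furan and the stereocentre untouched (the descriptor changes to S only because CH2I outranks the ester).

**Step 7**
Reactants: 15 hex-5-enoic acid; 16 (R)-4-benzyloxazolidin-2-one
Product: 18 (R)-4-benzyl-3-(hex-5-enoyl)oxazolidin-2-one, via mixed pivalic anhydride 17 (not isolated)
Conditions: PivCl, Et3N, THF, −20 °C; then LiCl, 16, −20 °C → rt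
Reagents that add atoms: none
Why: The same mixed-anhydride N-acylation as in step 1, applied to the enantiomeric auxiliary.

**Step 8**
Reactants: 18 (R)-4-benzyl-3-(hex-5-enoyl)oxazolidin-2-one
Product: 20 (R)-4-benzyl-3-[(2S)-2-(hydroxymethyl)hex-5-enoyl]oxazolidin-2-one, via trichlorotitanium Z-enolate 19 (not isolated)
Conditions: TiCl4, iPr2NEt, CH2Cl2, 0 °C; then 1,3,5-trioxane, TiCl4, 0 °C; aq NH4Cl
Reagents that add atoms: 1,3,5-trioxane, C1OCOCO1
Why: Evans-type titanium enolate hydroxymethylation as in step 2, in which the mirror-image auxiliary directs formaldehyde to the opposite enolate face and sets the future C2 centre as (2S) in 20.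

**Step 9**
Reactants: 20 (R)-4-benzyl-3-[(2S)-2-(hydroxymethyl)hex-5-enoyl]oxazolidin-2-one
Product: 21 methyl (2S)-2-(hydroxymethyl)hex-5-enoate
Conditions: MeMgBr, MeOH, CH2Cl2, 0 °C
Reagents that add atoms: methanol (as MeOMgBr), CO
Why: Transesterification of a β-hydroxy imide with bromomagnesium methoxide, in which magnesium chelation between the β-oxygen and the exocyclic carbonyl directs methoxide to that carbonyl and the medium is too weakly basic at 0 °C to epimerise the α-centre.

**Step 10**
Reactants: 21 methyl (2S)-2-(hydroxymethyl)hex-5-enoate; 22 2-methylbut-2-ene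
Product: 23 methyl (2S)-2-(hydroxymethyl)-6-methylhept-5-enoate
Conditions: RuCl2(=CHPh)(PCy3)(H2IMes) (second-generation Grubbs catalyst, 3 mol %), 22 (large excess), CH2Cl2, 35 °C, sealed
Reagents that add atoms: none
Why: Olefin cross-metathesis of the terminal alkene with 2-methylbut-2-ene in large excess caps the chain as the isopropylidene alkene with loss of propene, the free hydroxyl and the ester being tolerated by the ruthenium carbene.

**Step 11**
Reactants: 23 methyl (2S)-2-(hydroxymethyl)-6-methylhept-5-enoate
Product: 24 methyl (2R)-2-(iodomethyl)-6-methylhept-5-enoate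
Conditions: PPh3, imidazole, I2 (premixed), CH2Cl2, 0 °C, dark
Reagents that add atoms: iodine, II
Why: Appel-type iodination as in step 6, the premixed reagent leaving no free iodine for the trisubstituted alkene and the mild base and low temperature avoiding elimination to the acrylate.

**Step 12**
Reactants: 24 methyl (2R)-2-(iodomethyl)-6-methylhept-5-enoate
Product: 25 [(2R)-2-(methoxycarbonyl)-6-methylhept-5-en-1-yl]zinc iodide (THF solution, titrated with I2 and used at once)
Conditions: Zn dust (activated with BrCH2CH2Br and Me3SiCl), LiCl, THF, 25–30 °C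
Reagents that add atoms: zinc, [Zn]
Why: Direct insertion of activated zinc into the primary C–I bond gives a β-zincio ester (zinc homoenolate) that is not basic enough to deprotonate C2, has no β-leaving group and should not add to the remote trisubstituted alkene at room temperature.

**Step 13**
Reactants: 25 [(2R)-2-(methoxycarbonyl)-6-methylhept-5-en-1-yl]zinc iodide; 14 2-(trimethylsilyl)ethyl (2S)-5-(furan-3-yl)-2-(iodomethyl)pentanoate; 26 carbon monoxide
Product: 27 1-methyl 7-[2-(trimethylsilyl)ethyl] (2S,6R)-6-[3-(furan-3-yl)propyl]-2-(4-methylpent-3-en-1-yl)-4-oxoheptanedioate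
Conditions: [NiCl{N(C6H4-2-NMe2)2}] (10 mol %), 26 (1.5 equiv, sealed two-chamber vessel), 14 (1.0 equiv), 25 (1.5 equiv, slow addition), THF/NMP, 25 °C
Reagents that add atoms: none
Why: The pincer nickel chloride is alkylated by 25 through two-electron transmetalation, CO inserts into the Ni–C3 bond to give an acyl complex of divalent nickel, a monovalent nickel species abstracts iodine from 14, the resulting C5 primary radical is captured by the acyl complex, and reductive elimination from trivalent nickel forms the C4–C5 bond, so C3–C4 and C4–C5 are both made here. The closest known reaction type is the nickel-pincer-catalysed carbonylative Negishi coupling of primary alkyl iodides with alkylzinc halides to unsymmetrical dialkyl ketones. No ring closes and no stereocentre is formed; C2 and C6 are spectators because both partners are base-free homoenolate-type species and neither α-carbon is deprotonated. The iodide is placed on the furan half on purpose: the radical of the other half would be a hex-5-enyl radical able to cyclise 5-exo onto the trisubstituted alkene, whereas as a zinc reagent that half does not pass through a radical in this step. The selectivity needed is CO insertion ahead of direct alkyl–alkyl coupling and of β-hydride loss towards C2; the rigid amido-bis(amine) ligand disfavours β-hydride elimination, and slow addition of 25 under a small CO charge should keep the alkylnickel intercepted by CO without saturating the metal.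

**Step 14**
Reactants: 27 1-methyl 7-[2-(trimethylsilyl)ethyl] (2S,6R)-6-[3-(furan-3-yl)propyl]-2-(4-methylpent-3-en-1-yl)-4-oxoheptanedioate
Product: 28 C4 tosylhydrazone of 27 (E/Z mixture at C=N)
Conditions: TsNHNH2, EtOH, 40 °C
Reagents that add atoms: 4-methylbenzenesulfonohydrazide, Cc1ccc(cc1)S(=O)(=O)NN
Why: Condensation of the unhindered dialkyl ketone with tosylhydrazide under neutral conditions, to which the two esters, the furan and the alkene are inert.

**Step 15**
Reactants: 28 C4 tosylhydrazone of 27
Product: 30 1-methyl 7-[2-(trimethylsilyl)ethyl] (2R,6S)-6-[3-(furan-3-yl)propyl]-2-(4-methylpent-3-en-1-yl)heptanedioate, via N-boryl tosylhydrazine 29 (not isolated)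
Conditions: catecholborane, CHCl3, 0 °C → rt; then NaOAc·3H2O, reflux
Reagents that add atoms: none
Why: Kabalka variant of the Caglioti reduction, in which catecholborane delivers hydride to C4, acetate triggers loss of sulfinate and the diazene collapses to the methylene with loss of nitrogen, while esters, furan and alkene are inert and C2 and C6 are untouched (the descriptors change only because the chain loses its carbonyl priority).

**Step 16**
Reactants: 30 1-methyl 7-[2-(trimethylsilyl)ethyl] (2R,6S)-6-[3-(furan-3-yl)propyl]-2-(4-methylpent-3-en-1-yl)heptanedioate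
Product: 31 (2S,6R)-2-[3-(furan-3-yl)propyl]-6-(methoxycarbonyl)-10-methylundec-9-enoic acid (CNP0266677.2)
Conditions: Bu4NF, THF, 0 °C → rt; cold dilute HCl to pH 3–4
Reagents that add atoms: none
Why: Fluoride attacks silicon and the 2-silylethyl ester fragments to ethene, Me3SiF and the carboxylate, while the methyl ester and both α-centres are untouched under these conditions.

**Compound list**

1 | pent-4-enoic acid | C=CCCC(=O)O | starting material
2 | (S)-4-benzyloxazolidin-2-one | O=C1N[C@@H](Cc2ccccc2)CO1 | starting material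
3 | pent-4-enoic pivalic anhydride | C=CCCC(=O)OC(=O)C(C)(C)C | intermediate
4 | (S)-4-benzyl-3-(pent-4-enoyl)oxazolidin-2-one | O=C1OC[C@H](Cc2ccccc2)N1C(=O)CCC=C | intermediate
5 | trichlorotitanium Z-enolate of 4 | O=C1OC[C@H](Cc2ccccc2)N1/C(O[Ti](Cl)(Cl)Cl)=C/CC=C | intermediate
6 | (S)-4-benzyl-3-[(2R)-2-(hydroxymethyl)pent-4-enoyl]oxazolidin-2-one | O=C1OC[C@H](Cc2ccccc2)N1C(=O)[C@H](CC=C)CO | intermediate
7 | lithium (2R)-2-(hydroxymethyl)pent-4-eneperoxoate | [Li+].[O-]OC(=O)[C@H](CC=C)CO | intermediate
8 | (2R)-2-(hydroxymethyl)pent-4-enoic acid | OC(=O)[C@H](CC=C)CO | intermediate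
9 | 2-(trimethylsilyl)ethanol | C[Si](C)(C)CCO | starting material
10 | 2-(trimethylsilyl)ethyl (2R)-2-(hydroxymethyl)pent-4-enoate | C[Si](C)(C)CCOC(=O)[C@H](CC=C)CO | intermediate
11 | 3-bromofuran | Brc1ccoc1 | starting material
12 | 2-(trimethylsilyl)ethyl (2R)-5-(9-borabicyclo[3.3.1]nonan-9-yl)-2-{[(9-borabicyclo[3.3.1]nonan-9-yl)oxy]methyl}pentanoate | C[Si](C)(C)CCOC(=O)[C@H](CCCB1C2CCCC1CCC2)COB1C2CCCC1CCC2 | intermediate
13 | 2-(trimethylsilyl)ethyl (2R)-5-(furan-3-yl)-2-(hydroxymethyl)pentanoate | C[Si](C)(C)CCOC(=O)[C@H](CCCc1ccoc1)CO | intermediate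
14 | 2-(trimethylsilyl)ethyl (2S)-5-(furan-3-yl)-2-(iodomethyl)pentanoate | C[Si](C)(C)CCOC(=O)[C@H](CCCc1ccoc1)CI | intermediate
15 | hex-5-enoic acid | C=CCCCC(=O)O | starting material
16 | (R)-4-benzyloxazolidin-2-one | O=C1N[C@H](Cc2ccccc2)CO1 | starting material
17 | hex-5-enoic pivalic anhydride | C=CCCCC(=O)OC(=O)C(C)(C)C | intermediate
18 | (R)-4-benzyl-3-(hex-5-enoyl)oxazolidin-2-one | O=C1OC[C@@H](Cc2ccccc2)N1C(=O)CCCC=C | intermediate
19 | trichlorotitanium Z-enolate of 18 | O=C1OC[C@@H](Cc2ccccc2)N1/C(O[Ti](Cl)(Cl)Cl)=C/CCC=C | intermediate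
20 | (R)-4-benzyl-3-[(2S)-2-(hydroxymethyl)hex-5-enoyl]oxazolidin-2-one | O=C1OC[C@@H](Cc2ccccc2)N1C(=O)[C@@H](CCC=C)CO | intermediate
21 | methyl (2S)-2-(hydroxymethyl)hex-5-enoate | COC(=O)[C@@H](CCC=C)CO | intermediate
22 | 2-methylbut-2-ene | CC=C(C)C | starting material
23 | methyl (2S)-2-(hydroxymethyl)-6-methylhept-5-enoate | COC(=O)[C@@H](CCC=C(C)C)CO | intermediate
24 | methyl (2R)-2-(iodomethyl)-6-methylhept-5-enoate | COC(=O)[C@@H](CCC=C(C)C)CI | intermediate
25 | [(2R)-2-(methoxycarbonyl)-6-methylhept-5-en-1-yl]zinc iodide | COC(=O)[C@@H](CCC=C(C)C)C[Zn]I | intermediate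
26 | carbon monoxide | [C-]#[O+] | starting material
27 | 1-methyl 7-[2-(trimethylsilyl)ethyl] (2S,6R)-6-[3-(furan-3-yl)propyl]-2-(4-methylpent-3-en-1-yl)-4-oxoheptanedioate | COC(=O)[C@@H](CCC=C(C)C)CC(=O)C[C@@H](CCCc1ccoc1)C(=O)OCC[Si](C)(C)C | intermediate
28 | 1-methyl 7-[2-(trimethylsilyl)ethyl] (2S,6R)-6-[3-(furan-3-yl)propyl]-2-(4-methylpent-3-en-1-yl)-4-[2-(4-methylbenzenesulfonyl)hydrazinylidene]heptanedioate | COC(=O)[C@@H](CCC=C(C)C)CC(=NNS(=O)(=O)c1ccc(C)cc1)C[C@@H](CCCc2ccoc2)C(=O)OCC[Si](C)(C)C | intermediate
29 | N-(1,3,2-benzodioxaborol-2-yl) tosylhydrazine at C4 (both C4 epimers, which converge) | COC(=O)[C@@H](CCC=C(C)C)CC(N(B1Oc2ccccc2O1)NS(=O)(=O)c1ccc(C)cc1)C[C@@H](CCCc3ccoc3)C(=O)OCC[Si](C)(C)C | intermediate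
30 | 1-methyl 7-[2-(trimethylsilyl)ethyl] (2R,6S)-6-[3-(furan-3-yl)propyl]-2-(4-methylpent-3-en-1-yl)heptanedioate | COC(=O)[C@@H](CCC=C(C)C)CCC[C@@H](CCCc1ccoc1)C(=O)OCC[Si](C)(C)C | intermediate
31 | (2S,6R)-2-[3-(furan-3-yl)propyl]-6-(methoxycarbonyl)-10-methylundec-9-enoic acid | COC(=O)[C@@H](CCC=C(C)C)CCC[C@@H](CCCc1ccoc1)C(=O)O | target

**Step count and risks**

Total step count: 16. Longest linear sequence: 10 steps (steps 7–16; the other branch, steps 1–6 and 13–16, is equally long).

Steps most likely to fail:

1. Step 13. The alkylnickel may couple directly with the iodide without taking up CO, lose β-hydride towards C2, or be deactivated by excess CO; the iodide may also be reduced or homocoupled. Fallback, from 14 back to 27: zinc insertion into 14 (Zn dust, LiCl, THF) would give {(2S)-5-(furan-3-yl)-2-{[2-(trimethylsilyl)ethoxy]carbonyl}pentyl}zinc iodide F1. Carboxylation of F1 under CO2 (1 atm) with the zerovalent nickel complex [Ni(PCy3)2]2(N2) would give (3R)-6-(furan-3-yl)-3-{[2-(trimethylsilyl)ethoxy]carbonyl}hexanoic acid F2. EDC·HCl, DMAP and ethanethiol would convert it into 2-(trimethylsilyl)ethyl (2R)-2-[2-(ethylsulfanyl)-2-oxoethyl]-5-(furan-3-yl)pentanoate F3. Fukuyama coupling of F3 with zinc reagent 25 under PdCl2(PPh3)2 in THF/toluene would then give 27. C4 arrives as CO2 at the acid oxidation level and the two bonds are made in separate two-electron steps, so neither CO insertion competition nor an alkyl radical is involved.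

2. Step 5. Hydroboration may stall because the hydroxyl consumes borane, the alkylborane may protodeboronate, oxidative addition of the electron-rich bromide may be slow, or aqueous base may hydrolyse the ester. Fallback, from 10 back to 13: cross-metathesis of 10 with 3-ethenylfuran F4 (made from furan-3-carbaldehyde and Ph3P=CH2) under RuCl2(=CHPh)(PCy3)(H2IMes) would give 2-(trimethylsilyl)ethyl (2R,4E)-5-(furan-3-yl)-2-(hydroxymethyl)pent-4-enoate F5. Diimide (2-nitrobenzenesulfonohydrazide, Et3N, CH2Cl2) would then saturate the disubstituted alkene only and give 13.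

3. Step 4. The activated acid may be captured by the primary hydroxyl of a second molecule, giving oligoesters. Fallback, from 6 back to 10: TBSCl and imidazole would give (S)-4-benzyl-3-[(2R)-2-({[tert-butyl(dimethyl)silyl]oxy}methyl)pent-4-enoyl]oxazolidin-2-one F6. LiOH/H2O2 would give (2R)-2-({[tert-butyl(dimethyl)silyl]oxy}methyl)pent-4-enoic acid F7. EDC·HCl, DMAP and 9 would give 2-(trimethylsilyl)ethyl (2R)-2-({[tert-butyl(dimethyl)silyl]oxy}methyl)pent-4-enoate F8. Camphorsulfonic acid in MeOH at 0 °C would remove the silyl ether and give 10.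

**Further compounds**

F1 | step 13 | {(2S)-5-(furan-3-yl)-2-{[2-(trimethylsilyl)ethoxy]carbonyl}pentyl}zinc iodide | C[Si](C)(C)CCOC(=O)[C@H](CCCc1ccoc1)C[Zn]I
F2 | step 13 | (3R)-6-(furan-3-yl)-3-{[2-(trimethylsilyl)ethoxy]carbonyl}hexanoic acid | C[Si](C)(C)CCOC(=O)[C@H](CCCc1ccoc1)CC(=O)O
F3 | step 13 | 2-(trimethylsilyl)ethyl (2R)-2-[2-(ethylsulfanyl)-2-oxoethyl]-5-(furan-3-yl)pentanoate | C[Si](C)(C)CCOC(=O)[C@H](CCCc1ccoc1)CC(=O)SCC
F4 | step 5 | 3-ethenylfuran | C=Cc1ccoc1
F5 | step 5 | 2-(trimethylsilyl)ethyl (2R,4E)-5-(furan-3-yl)-2-(hydroxymethyl)pent-4-enoate | C[Si](C)(C)CCOC(=O)[C@H](C/C=C/c1ccoc1)CO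
F6 | step 4 | (S)-4-benzyl-3-[(2R)-2-({[tert-butyl(dimethyl)silyl]oxy}methyl)pent-4-enoyl]oxazolidin-2-one | O=C1OC[C@H](Cc2ccccc2)N1C(=O)[C@H](CC=C)CO[Si](C)(C)C(C)(C)C
F7 | step 4 | (2R)-2-({[tert-butyl(dimethyl)silyl]oxy}methyl)pent-4-enoic acid | OC(=O)[C@H](CC=C)CO[Si](C)(C)C(C)(C)C
F8 | step 4 | 2-(trimethylsilyl)ethyl (2R)-2-({[tert-butyl(dimethyl)silyl]oxy}methyl)pent-4-enoate | C[Si](C)(C)CCOC(=O)[C@H](CC=C)CO[Si](C)(C)C(C)(C)C
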